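**The decision.** The target is what I want from this plate, yet it is also what feeds the over-reaction product. So before charging I ask whether this recipe can build up much target, or whether reading later only moves it on.

| flask | substrate | reagent | remark | time |
|---|---|---|---|---|
| elm | 0.070 M | 0.055 M | run made earlier |  |
| cedar | 0.11 M | 0.055 M | run made earlier |  |
| zeta | 0.050 M | 0.0550 M |  | 2.5 min |
| epsilon | 0.050 M | 0.0550 M |  | 2.0 min |
| gamma | 0.050 M | 0.0550 M |  | 3.0 min |

| run | time / s | substrate / % | target / % | over-reaction product / % |
|---|---|---|---|---|
| elm | 10.0 | 99 | 1 | 1 |
| elm | 20.0 | 98 | 0 | 0 |
| elm | 30.0 | 97 | 5 | 4 |
| elm | 60.0 | 88 | 9 | 3 |
| elm | 120 | 61 | 15 | 27 |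
| cedar | 10.0 | 100 | 0 | 0 |
| cedar | 20.0 | 97 | 7 | 0 |
| cedar | 30.0 | 91 | 5 | 2 |
| cedar | 60.0 | 74 | 17 | 8 |
| cedar | 120 | 60 | 10 | 33 |

(each reading ± 2 percentage points)

- which of these there is most of at the end, counted by the substrate in it, zeta (target / substrate / over-reaction product)
- which of these there is most of at the end, counted by the substrate in it, epsilon (target / substrate / over-reaction product)
- which of these there is most of at the end, counted by the substrate in it, gamma (target / substrate / over-reaction product)
- the largest of these amounts at the end, in percent of the substrate charged, zeta
- the largest of these amounts at the end, in percent of the substrate charged, epsilon
- the largest of these amounts at the end, in percent of the substrate charged, gamma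

- the numbers in the tables scatter by 2 percentage points (one standard deviation)
- candidate steps: substrate + reagent + target -> 2 target; substrate + reagent -> target; target -> over-reaction product

**Balance ratio.** Substrate lost becomes target, and over-reaction product comes from target. Over a stretch of a run, substrate lost divided by over-reaction product gained therefore reads how much target is made per target used up. Above one the target grows, at one it passes its peak, and below one it shrinks. In the elm run, from 60.0 s to 120 s, this reads 1.12, with the scatter of the readings in it. The mean c(substrate) there is 0.0522 M and the mean c(reagent) is 0.0372 M.

**Carrying it over.** I set the direct step aside. Autocatalytic making and the draining of target both go with c(target), which cancels, so the ratio scales with c(substrate)·c(reagent). At the new charge it becomes 1.60, the balance ratio at the charge. This is above one, but not by much. It reaches one when the product has fallen to 0.625 of its charged value, which is about 79.1 % of the substrate left if both lose a like share. At that turn the substrate outweighs everything else together. But the ratio carries no clock, so it shows substrate leading at the turn and does not place my reading times against that turn. For a clock I have the readings: at 120 s the elm run still reads 61 % substrate against 27 % over-reaction product, and epsilon is read at that same time. So I commit to substrate for epsilon on that reading, and for zeta and gamma, which lie past the last reading, as a judgement. I keep this charge with the short readings.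

**The forecast.** It also names substrate each time, with 71 % for epsilon, 64 % for zeta and 58 % for gamma, and it keeps target low “because it drains quickly, which holds the autocatalysis back”. My ratio gives neither a clock nor these end amounts.

**The result.** Substrate is largest: 71.4 % in epsilon, 63.3 % in zeta, 57.2 % in gamma. At 2.00 min epsilon makes target 1.07 times faster than it uses it, each step taken net. My ratio, taken with what is left there, gives 0.844, so it calls the turn slightly early.

    substrate + reagent + target → 2 target (k = 17.7 /M²/s)
    substrate + reagent → target (k = 0.0101 /M/s)
    target → over-reaction product (k = 0.0266 /s)

**A second flask.** Epsilon read at 8.0 min has 42 % of its substrate and 46.9 % of its reagent left, so the ratio is 0.312, and target should be shrinking. The computed flask holds 0.792 % target, less than the 10.7 % at 2.00 min, and over-reaction product leads with 57.6 %.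

Readings and results were computed on assumed constants; noise was put on by code.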